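**Retrosynthetic overview**

- Kanzonol C is cut at the enone Cα–Cβ bond (aldol condensation) into a ring A methyl ketone and a ring B aldehyde. Both non-chelated phenols travel as i-Pr3Si ethers and are freed by fluoride in the last step.
- The strategy rests on ring B being a 1,3,4-trisubstituted benzene: C1 carries the side-chain carbon, C3 the prenyl CH2 and C4 the phenol oxygen. Ring B carbons C5, C6, C1, C2 are C3–C6 of methyl coumalate (the C5 ester sits on ring B C1). Ring B C3 and C4 are the two alkyne carbons of a prenyl-substituted siloxyalkyne, joined by [4+2] cycloaddition and loss of CO2.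
- The siloxyalkyne comes in one flask from methyl 4-methylpent-3-enoate (ester homologation to the ynolate, then O-silylation). The silyl group set there stays on as the ring B phenol protecting group.
- Ring A is bought as 2,4-dihydroxyacetophenone. Its C3 prenyl group is placed by Claisen rearrangement of the 4-O-(1,1-dimethylallyl) ether, steered to C3 by the hydrogen-bonded 2-OH/acetyl unit.
- Ring order: ring B is formed in step 2, ring A comes from the starting material, and no further ring is closed.

Key step: step 2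

**Route**

Step 1
Reactants: 1 methyl 4-methylpent-3-enoate
Product: 4 triisopropyl[(5-methylhex-4-en-1-yn-1-yl)oxy]silane, via lithium dibromoenolate 2 (not isolated), via lithium ynolate 3 (not isolated)
Conditions: CH2Br2, lithium 2,2,6,6-tetramethylpiperidide (2.1 equiv), THF, −78 °C, then 1; n-BuLi, −78 → 0 °C; i-Pr3SiOTf, −78 °C → rt
Reagents that add atoms: dibromomethane, BrCBr; triisopropylsilyl trifluoromethanesulfonate, CC(C)[Si](C(C)C)(C(C)C)OS(=O)(=O)C(F)(F)F
Why: Kowalski ester homologation, in which LiCHBr2 adds to the ester, dibromoenolate 2 undergoes Br/Li exchange and 1,2-shift of the prenyl CH2 group to the carbenoid carbon to give ynolate 3, and the ynolate oxygen is then silylated by the bulky silyl triflate to give the isolable silyl ynol ether.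

Step 2
Reactants: 4 triisopropyl[(5-methylhex-4-en-1-yn-1-yl)oxy]silane, 5 methyl coumalate (methyl 2-oxo-2H-pyran-5-carboxylate)
Product: 7 methyl 3-(3-methylbut-2-en-1-yl)-4-[(triisopropylsilyl)oxy]benzoate, via bicyclic lactone 6 (not isolated)
Conditions: PhMe, 4 Å MS, 90 °C, sealed tube
Reagents that add atoms: none
Why: The electron-rich siloxyalkyne and the electron-poor pyrone should combine in an asynchronous inverse-electron-demand Diels–Alder reaction in which the prenyl-bearing alkyne carbon bonds to pyrone C6 slightly ahead of the bond between the oxygen-bearing carbon and pyrone C3; the closest known reaction type is the pyrone Diels–Alder/decarboxylation of coumalates with ynamines, alkoxyalkynes and ketene acetals, which gives para-heteroatom benzoates. Ring closure is a [4+2] cycloaddition across C3/C6 of the pyrone to the bridged 2-oxabicyclo[2.2.2]octadienone 6, and ring B is then released by retro-[4+2] loss of CO2, which is irreversible and expected to be fast at this temperature. No stereocentre remains, since the two bridgehead centres of racemic 6 become aromatic carbons. The step needs one regiochemistry (oxygen para to the ester, prenyl meta), secured by matched polarisation: the carbon beta to the siloxy group is the nucleophilic end of 4, while C6 of 5 is the electrophilic end because it is beta to the C5 ester, delta to the lactone carbonyl and bound to the ring oxygen. It also needs chemoselectivity for the alkyne over the prenyl alkene, which the unactivated trisubstituted alkene cannot contest, and the bulky i-Pr3Si group holds back silyl transfer and the thermal 1,3-shift to a silylketene.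

Step 3
Reactants: 7 methyl 3-(3-methylbut-2-en-1-yl)-4-[(triisopropylsilyl)oxy]benzoate
Product: 8 {3-(3-methylbut-2-en-1-yl)-4-[(triisopropylsilyl)oxy]phenyl}methanol
Conditions: i-Bu2AlH (2.5 equiv), CH2Cl2, −78 → 0 °C; aq KNa tartrate
Reagents that add atoms: none
Why: Aluminium hydride reduction of an aryl ester to the benzylic alcohol, with the aryl silyl ether and the isolated trisubstituted alkene inert to the hydride at low temperature.

Step 4
Reactants: 8 {3-(3-methylbut-2-en-1-yl)-4-[(triisopropylsilyl)oxy]phenyl}methanol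
Product: 9 3-(3-methylbut-2-en-1-yl)-4-[(triisopropylsilyl)oxy]benzaldehyde
Conditions: activated MnO2 (excess), CH2Cl2, rt
Reagents that add atoms: none
Why: MnO2 oxidation is selective for benzylic alcohols, stops at the aldehyde and leaves the prenyl alkene and the silyl ether untouched.

Step 5
Reactants: 10 2,4-dihydroxyacetophenone, 11 3-chloro-3-methylbut-1-yne
Product: 12 1-[2-hydroxy-4-(2-methylbut-3-yn-2-yloxy)phenyl]ethanone
Conditions: K2CO3, KI, CuI (cat.), acetone, reflux
Reagents that add atoms: none
Why: Copper-assisted O-alkylation of a phenol with a tertiary propargylic chloride (Williamson-type etherification), confined to the 4-OH because the 2-OH is held in a hydrogen bond to the acetyl carbonyl and is far less nucleophilic.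

Step 6
Reactants: 12 1-[2-hydroxy-4-(2-methylbut-3-yn-2-yloxy)phenyl]ethanone
Product: 13 1-[2-hydroxy-4-(2-methylbut-3-en-2-yloxy)phenyl]ethanone
Conditions: H2 (1 atm), Pd/CaCO3 poisoned with Pb(OAc)2 (Lindlar catalyst), quinoline, EtOAc, rt
Reagents that add atoms: none
Why: Lindlar semi-hydrogenation stops at the terminal alkene on the poisoned palladium surface and does not reduce the aryl ketone or the arene.

Step 7
Reactants: 13 1-[2-hydroxy-4-(2-methylbut-3-en-2-yloxy)phenyl]ethanone
Product: 15 1-[2,4-dihydroxy-3-(3-methylbut-2-en-1-yl)phenyl]ethanone, via cyclohexadienone 14 (not isolated)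
Conditions: PhNEt2, 130 °C
Reagents that add atoms: none
Why: Aromatic Claisen rearrangement ([3,3]) of the aryl 1,1-dimethylallyl ether delivers a normal prenyl group, and it should go to C3 instead of C5 because the chelated 2-hydroxyacetophenone unit localises double-bond character in the C3–C4 bond, after which dienone 14 tautomerises to the phenol.

Step 8
Reactants: 15 1-[2,4-dihydroxy-3-(3-methylbut-2-en-1-yl)phenyl]ethanone
Product: 16 1-{2-hydroxy-3-(3-methylbut-2-en-1-yl)-4-[(triisopropylsilyl)oxy]phenyl}ethanone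
Conditions: i-Pr3SiCl, imidazole, DMF, rt
Reagents that add atoms: triisopropylsilyl chloride, CC(C)[Si](Cl)(C(C)C)C(C)C
Why: Phenol silylation with a bulky silyl chloride takes the free 4-OH and leaves the 2-OH, which is hydrogen-bonded to the carbonyl and flanked by acetyl and prenyl groups.

Step 9
Reactants: 16 1-{2-hydroxy-3-(3-methylbut-2-en-1-yl)-4-[(triisopropylsilyl)oxy]phenyl}ethanone, 9 3-(3-methylbut-2-en-1-yl)-4-[(triisopropylsilyl)oxy]benzaldehyde
Product: 19 (E)-1-{2-hydroxy-3-(3-methylbut-2-en-1-yl)-4-[(triisopropylsilyl)oxy]phenyl}-3-{3-(3-methylbut-2-en-1-yl)-4-[(triisopropylsilyl)oxy]phenyl}prop-2-en-1-one, via dilithium enolate 17 (not isolated), via dilithium aldolate 18 (not isolated)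
Conditions: LiN(SiMe3)2 (2.2 equiv), THF, −78 °C; then 9, −78 °C → rt; aq NH4Cl
Reagents that add atoms: none
Why: Lithium amide-mediated Claisen–Schmidt (aldol) condensation, in which phenoxide/enolate 17 adds to the non-enolisable aldehyde and aldolate 18 relays the alpha proton and expels lithium hydroxide (E1cB) on warming to give the thermodynamically favoured E enone, while the absence of aqueous hydroxide and alcohol solvent should keep the aryl silyl ethers in place.

Step 10
Reactants: 19 (E)-1-{2-hydroxy-3-(3-methylbut-2-en-1-yl)-4-[(triisopropylsilyl)oxy]phenyl}-3-{3-(3-methylbut-2-en-1-yl)-4-[(triisopropylsilyl)oxy]phenyl}prop-2-en-1-one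
Product: 20 kanzonol C, (E)-1-[2,4-dihydroxy-3-(3-methylbut-2-en-1-yl)phenyl]-3-[4-hydroxy-3-(3-methylbut-2-en-1-yl)phenyl]prop-2-en-1-one
Conditions: Bu4NF, AcOH, THF, 0 °C → rt
Reagents that add atoms: none
Why: Fluoride cleavage of both aryl silyl ethers, buffered with acetic acid so that the phenoxides are protonated at once and neither oxa-Michael closure to the flavanone nor acid-induced chroman formation from the ortho-prenyl phenols should occur; the E double bond is not touched.

**Compound list**

1 | methyl 4-methylpent-3-enoate | COC(=O)CC=C(C)C | starting material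
2 | lithium 1,1-dibromo-5-methylhexa-1,4-dien-2-olate | [Li+].[O-]C(CC=C(C)C)=C(Br)Br | intermediate
3 | lithium 5-methylhex-4-en-1-yn-1-olate | [Li+].[O-]C#CCC=C(C)C | intermediate
4 | triisopropyl[(5-methylhex-4-en-1-yn-1-yl)oxy]silane | CC(C)=CCC#CO[Si](C(C)C)(C(C)C)C(C)C | intermediate
5 | methyl coumalate (methyl 2-oxo-2H-pyran-5-carboxylate) | COC(=O)C1=COC(=O)C=C1 | starting material
6 | methyl 7-(3-methylbut-2-en-1-yl)-3-oxo-8-[(triisopropylsilyl)oxy]-2-oxabicyclo[2.2.2]octa-5,7-diene-6-carboxylate (racemic, bridgeheads fixed by the bicycle) | COC(=O)C1=CC2C(=O)OC1C(CC=C(C)C)=C2O[Si](C(C)C)(C(C)C)C(C)C | intermediate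
7 | methyl 3-(3-methylbut-2-en-1-yl)-4-[(triisopropylsilyl)oxy]benzoate | COC(=O)c1ccc(O[Si](C(C)C)(C(C)C)C(C)C)c(CC=C(C)C)c1 | intermediate
8 | {3-(3-methylbut-2-en-1-yl)-4-[(triisopropylsilyl)oxy]phenyl}methanol | OCc1ccc(O[Si](C(C)C)(C(C)C)C(C)C)c(CC=C(C)C)c1 | intermediate
9 | 3-(3-methylbut-2-en-1-yl)-4-[(triisopropylsilyl)oxy]benzaldehyde | O=Cc1ccc(O[Si](C(C)C)(C(C)C)C(C)C)c(CC=C(C)C)c1 | intermediate
10 | 2,4-dihydroxyacetophenone | CC(=O)c1ccc(O)cc1O | starting material
11 | 3-chloro-3-methylbut-1-yne | C#CC(C)(C)Cl | starting material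
12 | 1-[2-hydroxy-4-(2-methylbut-3-yn-2-yloxy)phenyl]ethanone | CC(=O)c1ccc(OC(C)(C)C#C)cc1O | intermediate
13 | 1-[2-hydroxy-4-(2-methylbut-3-en-2-yloxy)phenyl]ethanone | CC(=O)c1ccc(OC(C)(C)C=C)cc1O | intermediate
14 | 4-acetyl-5-hydroxy-6-(3-methylbut-2-en-1-yl)cyclohexa-2,4-dien-1-one (racemic) | CC(=O)C1=C(O)C(CC=C(C)C)C(=O)C=C1 | intermediate
15 | 1-[2,4-dihydroxy-3-(3-methylbut-2-en-1-yl)phenyl]ethanone | CC(=O)c1ccc(O)c(CC=C(C)C)c1O | intermediate
16 | 1-{2-hydroxy-3-(3-methylbut-2-en-1-yl)-4-[(triisopropylsilyl)oxy]phenyl}ethanone | CC(=O)c1ccc(O[Si](C(C)C)(C(C)C)C(C)C)c(CC=C(C)C)c1O | intermediate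
17 | dilithium 2-(1-oxidoethenyl)-6-(3-methylbut-2-en-1-yl)-5-[(triisopropylsilyl)oxy]phenolate | [Li+].[Li+].C=C([O-])c1ccc(O[Si](C(C)C)(C(C)C)C(C)C)c(CC=C(C)C)c1[O-] | intermediate
18 | dilithium salt of the aldol adduct, 3-hydroxy-1-{2-hydroxy-3-prenyl-4-[(triisopropylsilyl)oxy]phenyl}-3-{3-prenyl-4-[(triisopropylsilyl)oxy]phenyl}propan-1-one (racemic) | [Li+].[Li+].[O-]C(CC(=O)c1ccc(O[Si](C(C)C)(C(C)C)C(C)C)c(CC=C(C)C)c1[O-])c1ccc(O[Si](C(C)C)(C(C)C)C(C)C)c(CC=C(C)C)c1 | intermediate
19 | (E)-1-{2-hydroxy-3-(3-methylbut-2-en-1-yl)-4-[(triisopropylsilyl)oxy]phenyl}-3-{3-(3-methylbut-2-en-1-yl)-4-[(triisopropylsilyl)oxy]phenyl}prop-2-en-1-one | CC(C)=CCc1cc(/C=C/C(=O)c2ccc(O[Si](C(C)C)(C(C)C)C(C)C)c(CC=C(C)C)c2O)ccc1O[Si](C(C)C)(C(C)C)C(C)C | intermediate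
20 | kanzonol C, (E)-1-[2,4-dihydroxy-3-(3-methylbut-2-en-1-yl)phenyl]-3-[4-hydroxy-3-(3-methylbut-2-en-1-yl)phenyl]prop-2-en-1-one | CC(C)=CCc1cc(/C=C/C(=O)c2ccc(O)c(CC=C(C)C)c2O)ccc1O | target

**Step count and risks**

Total step count: 10. Longest linear sequence: 6 steps (steps 1–4, 9, 10, or equally steps 5–8, 9, 10).

Steps most likely to fail:

1. Step 2 (key cycloaddition). The first C–C bond could form without ring closure, leading to opening of the pyrone ring or silyl transfer from the zwitterion. The siloxyalkyne could also isomerise thermally by 1,3-silyl shift before it reacts, or add with reversed orientation. The fallback abandons the pyrone and builds the same arene by a Claisen route. It sets out from 11, which is O-alkylated onto purchased methyl 4-hydroxybenzoate (K2CO3, KI, CuI, acetone, reflux) to give methyl 4-(2-methylbut-3-yn-2-yloxy)benzoate F1. Semi-hydrogenation (H2, Pd/CaCO3 poisoned with Pb(OAc)2, quinoline) should give methyl 4-(2-methylbut-3-en-2-yloxy)benzoate F2, and heating (PhNEt2, 150 °C) should give methyl 4-hydroxy-3-(3-methylbut-2-en-1-yl)benzoate F3. Silylation (i-Pr3SiCl, imidazole, DMF) comes back to the route at 7.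

2. Step 1 (ynolate formation). The doubly activated allylic alpha CH2 of 1, or of the dibromoketone on the wrong side, could be deprotonated by the amide base instead of undergoing addition and rearrangement. Residual bases could also consume the silyl triflate. The fallback reaches the ynolate by acetylide oxidation and sets out from 1. Partial reduction (i-Bu2AlH, 1 equiv, CH2Cl2, −78 °C) should give 4-methylpent-3-enal F4, and Corey–Fuchs olefination (CBr4, PPh3, CH2Cl2, 0 °C) should give 1,1-dibromo-5-methylhexa-1,4-diene F5. Treatment with n-BuLi (2 equiv, THF, −78 °C) should give (5-methylhex-4-en-1-yn-1-yl)lithium F6, which is oxidised with lithium tert-butyl peroxide (t-BuOOH, LiN(SiMe3)2, −78 → 0 °C). This comes back to the route at ynolate 3, which is silylated to 4 as in step 1.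

3. Step 9 (condensation). The dilithium aldolate could stall before elimination or revert by retro-aldol. Free amide could add to the aldehyde, and the lithium hydroxide released could strip the silyl groups unevenly. The fallback changes to base-stable acetal protection and the classical hydroxide Claisen–Schmidt reaction, and it sets out from 9 and 15. Desilylation of 9 (Bu4NF, THF, 0 °C) should give 4-hydroxy-3-(3-methylbut-2-en-1-yl)benzaldehyde F7, and MOMCl, i-Pr2NEt, CH2Cl2 should give 4-(methoxymethoxy)-3-(3-methylbut-2-en-1-yl)benzaldehyde F8. Ketone 15 with MOMCl (1.1 equiv), i-Pr2NEt should give 1-[2-hydroxy-4-(methoxymethoxy)-3-(3-methylbut-2-en-1-yl)phenyl]ethanone F9. Condensation of F8 and F9 (KOH, EtOH/H2O, rt) should give (E)-1-[2-hydroxy-4-(methoxymethoxy)-3-(3-methylbut-2-en-1-yl)phenyl]-3-[4-(methoxymethoxy)-3-(3-methylbut-2-en-1-yl)phenyl]prop-2-en-1-one F10. Brief acid methanolysis (3 M HCl, MeOH, 50 °C) comes back to the route at 20.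

**Further compounds**

F1 | step 2 | methyl 4-(2-methylbut-3-yn-2-yloxy)benzoate | COC(=O)c1ccc(OC(C)(C)C#C)cc1
F2 | step 2 | methyl 4-(2-methylbut-3-en-2-yloxy)benzoate | COC(=O)c1ccc(OC(C)(C)C=C)cc1
F3 | step 2 | methyl 4-hydroxy-3-(3-methylbut-2-en-1-yl)benzoate | COC(=O)c1ccc(O)c(CC=C(C)C)c1
F4 | step 1 | 4-methylpent-3-enal | CC(C)=CCC=O
F5 | step 1 | 1,1-dibromo-5-methylhexa-1,4-diene | CC(C)=CCC=C(Br)Br
F6 | step 1 | (5-methylhex-4-en-1-yn-1-yl)lithium | [Li]C#CCC=C(C)C
F7 | step 9 | 4-hydroxy-3-(3-methylbut-2-en-1-yl)benzaldehyde | O=Cc1ccc(O)c(CC=C(C)C)c1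
F8 | step 9 | 4-(methoxymethoxy)-3-(3-methylbut-2-en-1-yl)benzaldehyde | COCOc1ccc(C=O)cc1CC=C(C)C
F9 | step 9 | 1-[2-hydroxy-4-(methoxymethoxy)-3-(3-methylbut-2-en-1-yl)phenyl]ethanone | CC(=O)c1ccc(OCOC)c(CC=C(C)C)c1O
F10 | step 9 | (E)-1-[2-hydroxy-4-(methoxymethoxy)-3-(3-methylbut-2-en-1-yl)phenyl]-3-[4-(methoxymethoxy)-3-(3-methylbut-2-en-1-yl)phenyl]prop-2-en-1-one | CC(C)=CCc1cc(/C=C/C(=O)c2ccc(OCOC)c(CC=C(C)C)c2O)ccc1OCOC
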